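Assumption: atoms carry germacrane numbers (C6 lactone carbinol, C7 ring-fusion CH, C8 ester carbinol, C10 tertiary carbinol, C3 ketone, C11–C13 acrylate unit). The SMILES is read literally: 6S,7R,8R,10R, cis-fused lactone, 1E,4Z, (S)-2-methylbutanoate.

**Retrosynthetic overview**
1. Ten-membered carbocycle, formed last: carbonylative Stille macrocyclisation of 24; CO becomes C3 and joins the (Z)-vinyl iodide carbon C4 to the (E)-vinylstannane carbon C2.
2. cis-γ-Lactone, formed first: TES removal and lactonisation of C6–OH onto the acrylate ester, after C8–OH has been acylated.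
3. C7–C8 bond and both stereocentres: indium-mediated 2-(methoxycarbonyl)allylation of aldehyde 18 by allylic bromide 13.
4. 13 from D-glyceraldehyde acetonide (C6) by Stork–Zhao iodo-olefination, Morita–Baylis–Hillman reaction and SN2′ bromination.
5. 18 from (E)-3-methylpent-2-en-4-yn-1-ol by Sharpless epoxidation (C10), Red-Al opening, hydrostannation and oxidation.

**Route**

Step 1
Reactants: 1 (R)-2,2-dimethyl-1,3-dioxolane-4-carbaldehyde (D-glyceraldehyde acetonide); 2 ethyltriphenylphosphonium iodide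
Product: 6 (4S)-4-[(1Z)-2-iodoprop-1-en-1-yl]-2,2-dimethyl-1,3-dioxolane, via ethylidenetriphenylphosphorane 3 (not isolated), via (1-iodoethyl)triphenylphosphonium iodide 4 (not isolated), via (1-iodoethylidene)triphenylphosphorane 5 (not isolated)
Conditions: 2, n-BuLi, THF, rt; I2, −78 °C; NaN(SiMe3)2, −20 °C; then 1, −78 °C to rt
Reagents that add atoms: iodine, I-I
Why: Stork–Zhao-type Wittig olefination in which the α-iodo ylide 5 reacts at −78 °C through the kinetically favoured cis-oxaphosphetane to give the (Z)-iodoalkene (iodine cis to C6, usually at least 10:1), while the dioxolane stereocentre (future C6, from the chiral pool) is untouched.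

Step 2
Reactants: 6 (4S)-4-[(1Z)-2-iodoprop-1-en-1-yl]-2,2-dimethyl-1,3-dioxolane
Product: 7 (2S,3Z)-4-iodopent-3-ene-1,2-diol
Conditions: AcOH/H2O (4:1), 40 °C
Reagents that add atoms: none
Why: Acid-catalysed acetal hydrolysis that leaves the vinyl iodide and the stereocentre unchanged.

Step 3
Reactants: 7 (2S,3Z)-4-iodopent-3-ene-1,2-diol
Product: 8 (2S,3Z)-4-iodo-1,2-bis(triethylsilyloxy)pent-3-ene
Conditions: TESCl, imidazole, DMAP (cat.), CH2Cl2, 0 °C to rt
Reagents that add atoms: chlorotriethylsilane, CC[Si](Cl)(CC)CC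
Why: Standard imidazole-promoted silylation of both hydroxyl groups.

Step 4
Reactants: 8 (2S,3Z)-4-iodo-1,2-bis(triethylsilyloxy)pent-3-ene
Product: 10 (2S,3Z)-4-iodo-2-(triethylsilyloxy)pent-3-enal, via alkoxydimethylsulfonium chloride 9 (not isolated)
Conditions: (COCl)2, DMSO, CH2Cl2, −78 to −40 °C; then Et3N, −78 to 0 °C
Reagents that add atoms: none
Why: Swern oxidation of a bis-TES ether, in which the chlorosulfonium reagent cleaves only the unhindered primary silyl ether and the alkoxysulfonium salt 9 collapses to the aldehyde on adding Et3N, the cold work-up keeping the α-silyloxy stereocentre intact.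

Step 5
Reactants: 10 (2S,3Z)-4-iodo-2-(triethylsilyloxy)pent-3-enal; 11 methyl acrylate
Product: 12 methyl (4S,5Z)-3-hydroxy-6-iodo-2-methylidene-4-(triethylsilyloxy)hept-5-enoate (both C3 epimers)
Conditions: DABCO, 11 (3 equiv), 1,4-dioxane/H2O (1:1), rt
Reagents that add atoms: none
Why: Morita–Baylis–Hillman reaction, whose new carbinol (future C7) forms as an epimer mixture that does not matter because this carbon becomes sp2 in step 6.

Step 6
Reactants: 12 methyl (4S,5Z)-3-hydroxy-6-iodo-2-methylidene-4-(triethylsilyloxy)hept-5-enoate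
Product: 13 methyl (2Z,4R,5Z)-2-(bromomethyl)-6-iodo-4-(triethylsilyloxy)hepta-2,5-dienoate
Conditions: NBS, Me2S, CH2Cl2, 0 °C to rt
Reagents that add atoms: N-bromosuccinimide, O=C1CCC(=O)N1Br
Why: Corey–Kim-type activation of the allylic alcohol followed by SN2′ attack of bromide gives the conjugated primary allylic bromide as the favoured (2Z) isomer (CH2Br cis to C6), the TES ether and vinyl iodide being inert.

Step 7
Reactants: 14 (2E)-3-methylpent-2-en-4-yn-1-ol
Product: 15 [(2S,3S)-3-ethynyl-3-methyloxiran-2-yl]methanol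
Conditions: Ti(OiPr)4 (10 mol %), L-(+)-diethyl tartrate (12 mol %), t-BuOOH, 4 Å MS, CH2Cl2, −20 °C
Reagents that add atoms: tert-butyl hydroperoxide, CC(C)(C)OO
Why: Sharpless asymmetric epoxidation in which, as for geraniol, L-(+)-diethyl tartrate directs oxygen to the face that gives the (2S,3S)-epoxide, fixing the future C10 configuration, while the alkyne does not react.

Step 8
Reactants: 15 [(2S,3S)-3-ethynyl-3-methyloxiran-2-yl]methanol
Product: 16 (3R)-3-methylpent-4-yne-1,3-diol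
Conditions: NaAlH2(OCH2CH2OCH3)2, THF, 0 °C; Rochelle salt work-up
Reagents that add atoms: none
Why: Hydroxyl-directed epoxide reduction in which the primary alkoxyaluminate delivers hydride intramolecularly to C2 (future C9), so the C3–O bond and its configuration are kept and the 1,3-diol results, the terminal alkyne being only deprotonated at 0 °C.

Step 9
Reactants: 16 (3R)-3-methylpent-4-yne-1,3-diol
Product: 17 (3R,4E)-3-methyl-5-(tributylstannyl)pent-4-ene-1,3-diol
Conditions: Bu3SnH, PdCl2(PPh3)2 (2 mol %), THF, 0 °C to rt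
Reagents that add atoms: tributylstannane, CCCC[SnH](CCCC)CCCC
Why: Palladium-catalysed syn-hydrostannation in which the fully substituted propargylic carbon steers tin to the terminal carbon and gives the (E)-β-stannyl alkene.

Step 10
Reactants: 17 (3R,4E)-3-methyl-5-(tributylstannyl)pent-4-ene-1,3-diol
Product: 18 (3R,4E)-3-hydroxy-3-methyl-5-(tributylstannyl)pent-4-enal
Conditions: DMP, NaHCO3, CH2Cl2, 0 °C; used crude
Reagents that add atoms: none
Why: Dess–Martin oxidation of the only oxidisable (primary) alcohol, buffered so that the vinylstannane and the β-hydroxy aldehyde survive.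

Step 11
Reactants: 13 methyl (2Z,4R,5Z)-2-(bromomethyl)-6-iodo-4-(triethylsilyloxy)hepta-2,5-dienoate; 18 (3R,4E)-3-hydroxy-3-methyl-5-(tributylstannyl)pent-4-enal
Product: 20 methyl (3R,4R,6R,7E)-4,6-dihydroxy-3-[(1R,2Z)-3-iodo-1-(triethylsilyloxy)but-2-en-1-yl]-6-methyl-2-methylidene-8-(tributylstannyl)oct-7-enoate, via allylindium reagent 19 (not isolated)
Conditions: indium powder, THF/H2O (1:1), rt
Reagents that add atoms: none
Why: Indium-mediated Barbier-type 2-(alkoxycarbonyl)allylation in which reagent 19 adds through its γ-carbon (C7) in a chair Zimmerman–Traxler transition state with the C6 substituent, cis to the CH2–In group, axial (7,8-syn adduct, hence 8R), and the aldehyde attacks C7 anti to the C6–C5 bond with H-6 eclipsing the alkene to minimise A(1,3) strain and the OTES group outside (hence 7R).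

Step 12
Reactants: 20 methyl (3R,4R,6R,7E)-4,6-dihydroxy-3-[(1R,2Z)-3-iodo-1-(triethylsilyloxy)but-2-en-1-yl]-6-methyl-2-methylidene-8-(tributylstannyl)oct-7-enoate; 21 (2S)-2-methylbutanoic anhydride
Product: 22 methyl (3R,4R,6R,7E)-6-hydroxy-3-[(1R,2Z)-3-iodo-1-(triethylsilyloxy)but-2-en-1-yl]-6-methyl-2-methylidene-4-{[(2S)-2-methylbutanoyl]oxy}-8-(tributylstannyl)oct-7-enoate
Conditions: DMAP (cat.), Et3N, CH2Cl2, 0 °C
Reagents that add atoms: none
Why: DMAP-catalysed acylation of the secondary C8 hydroxyl (the tertiary C10 hydroxyl does not react), run cold so that it outpaces lactonisation of C8–OH onto the methyl ester, the acyl stereocentre coming from 21.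

Step 13
Reactants: 22 methyl (3R,4R,6R,7E)-6-hydroxy-3-[(1R,2Z)-3-iodo-1-(triethylsilyloxy)but-2-en-1-yl]-6-methyl-2-methylidene-4-{[(2S)-2-methylbutanoyl]oxy}-8-(tributylstannyl)oct-7-enoate
Product: 24 (1R,3R,4E)-3-hydroxy-1-{(2R,3R)-2-[(1Z)-2-iodoprop-1-en-1-yl]-4-methylidene-5-oxooxolan-3-yl}-3-methyl-5-(tributylstannyl)pent-4-en-1-yl (2S)-2-methylbutanoate, via desilylated hydroxy ester 23 (not isolated)
Conditions: PPTS, MeOH, 0 °C to rt; then PPTS (cat.), PhMe, 45 °C
Reagents that add atoms: none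
Why: Acid-catalysed methanolysis of the allylic TES ether gives 23, whose C6 hydroxyl undergoes 5-exo-trig lactonisation onto the acrylate ester; only the 6,12-lactone can form because O-8 is acylated, and the C6/C7 configuration set earlier makes it cis-fused.

Step 14
Reactants: 24 (1R,3R,4E)-3-hydroxy-1-{(2R,3R)-2-[(1Z)-2-iodoprop-1-en-1-yl]-4-methylidene-5-oxooxolan-3-yl}-3-methyl-5-(tributylstannyl)pent-4-en-1-yl (2S)-2-methylbutanoate
Product: 25 (3aR,4R,6R,7E,10Z,11aS)-6-hydroxy-6,10-dimethyl-3-methylidene-2,9-dioxo-2,3,3a,4,5,6,9,11a-octahydrocyclodeca[b]furan-4-yl (2S)-2-methylbutanoate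
Conditions: Pd2(dba)3 (10 mol %), AsPh3 (40 mol %), CO (1 atm), NMP/THF, 50 °C, 1 mM, syringe-pump addition
Reagents that add atoms: carbon monoxide, [C-]#[O+]
Why: Proposed new method: intramolecular carbonylative Stille coupling closing a ten-membered ring, in which zerovalent palladium inserts into the (Z)-vinyl iodide, CO insertion gives the acyl–palladium species, and transmetalation from the tethered (E)-vinylstannane followed by reductive elimination forms C3–C4 and C2–C3 with retention of both alkene geometries; the closest known reactions are carbonylative Stille macrocyclisations to eleven-membered and larger cross-conjugated dienones, and the cis-fused lactone holds both arms on one face to favour closure.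

**Compound list**
1 | (R)-2,2-dimethyl-1,3-dioxolane-4-carbaldehyde | O=C[C@H]1COC(C)(C)O1 | starting material
2 | ethyltriphenylphosphonium iodide | CC[P+](c1ccccc1)(c1ccccc1)c1ccccc1.[I-] | starting material
3 | ethylidenetriphenylphosphorane | CC=P(c1ccccc1)(c1ccccc1)c1ccccc1 | intermediate
4 | (1-iodoethyl)triphenylphosphonium iodide | CC(I)[P+](c1ccccc1)(c1ccccc1)c1ccccc1.[I-] | intermediate
5 | (1-iodoethylidene)triphenylphosphorane | CC(I)=P(c1ccccc1)(c1ccccc1)c1ccccc1 | intermediate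
6 | (4S)-4-[(1Z)-2-iodoprop-1-en-1-yl]-2,2-dimethyl-1,3-dioxolane | CC(/I)=C/[C@H]1COC(C)(C)O1 | intermediate
7 | (2S,3Z)-4-iodopent-3-ene-1,2-diol | CC(/I)=C/[C@H](O)CO | intermediate
8 | (2S,3Z)-4-iodo-1,2-bis(triethylsilyloxy)pent-3-ene | CC(/I)=C/[C@H](O[Si](CC)(CC)CC)CO[Si](CC)(CC)CC | intermediate
9 | dimethyl{[(2S,3Z)-4-iodo-2-(triethylsilyloxy)pent-3-en-1-yl]oxy}sulfonium chloride | CC(/I)=C/[C@H](O[Si](CC)(CC)CC)CO[S+](C)C.[Cl-] | intermediate
10 | (2S,3Z)-4-iodo-2-(triethylsilyloxy)pent-3-enal | CC(/I)=C/[C@H](O[Si](CC)(CC)CC)C=O | intermediate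
11 | methyl acrylate | C=CC(=O)OC | starting material
12 | methyl (4S,5Z)-3-hydroxy-6-iodo-2-methylidene-4-(triethylsilyloxy)hept-5-enoate (C3 epimers) | COC(=O)C(=C)C(O)[C@@H](O[Si](CC)(CC)CC)/C=C(/C)I | intermediate
13 | methyl (2Z,4R,5Z)-2-(bromomethyl)-6-iodo-4-(triethylsilyloxy)hepta-2,5-dienoate | COC(=O)/C(CBr)=C/[C@@H](O[Si](CC)(CC)CC)/C=C(/C)I | intermediate
14 | (2E)-3-methylpent-2-en-4-yn-1-ol | C#C/C(C)=C/CO | starting material
15 | [(2S,3S)-3-ethynyl-3-methyloxiran-2-yl]methanol | OC[C@@H]1O[C@@]1(C)C#C | intermediate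
16 | (3R)-3-methylpent-4-yne-1,3-diol | OCC[C@@](C)(O)C#C | intermediate
17 | (3R,4E)-3-methyl-5-(tributylstannyl)pent-4-ene-1,3-diol | OCC[C@@](C)(O)/C=C/[Sn](CCCC)(CCCC)CCCC | intermediate
18 | (3R,4E)-3-hydroxy-3-methyl-5-(tributylstannyl)pent-4-enal | O=CC[C@@](C)(O)/C=C/[Sn](CCCC)(CCCC)CCCC | intermediate
19 | allylindium reagent from 13 (monovalent indium on the former CH2Br carbon) | COC(=O)/C(C[In])=C/[C@@H](O[Si](CC)(CC)CC)/C=C(/C)I | intermediate
20 | methyl (3R,4R,6R,7E)-4,6-dihydroxy-3-[(1R,2Z)-3-iodo-1-(triethylsilyloxy)but-2-en-1-yl]-6-methyl-2-methylidene-8-(tributylstannyl)oct-7-enoate | C=C(C(=O)OC)[C@@H]([C@@H](O[Si](CC)(CC)CC)/C=C(/C)I)[C@H](O)C[C@@](C)(O)/C=C/[Sn](CCCC)(CCCC)CCCC | intermediate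
21 | (2S)-2-methylbutanoic anhydride | CC[C@H](C)C(=O)OC(=O)[C@@H](C)CC | starting material
22 | methyl (3R,4R,6R,7E)-6-hydroxy-3-[(1R,2Z)-3-iodo-1-(triethylsilyloxy)but-2-en-1-yl]-6-methyl-2-methylidene-4-{[(2S)-2-methylbutanoyl]oxy}-8-(tributylstannyl)oct-7-enoate | C=C(C(=O)OC)[C@@H]([C@@H](O[Si](CC)(CC)CC)/C=C(/C)I)[C@H](OC(=O)[C@@H](C)CC)C[C@@](C)(O)/C=C/[Sn](CCCC)(CCCC)CCCC | intermediate
23 | methyl (3S,4R,6R,7E)-6-hydroxy-3-[(1R,2Z)-1-hydroxy-3-iodobut-2-en-1-yl]-6-methyl-2-methylidene-4-{[(2S)-2-methylbutanoyl]oxy}-8-(tributylstannyl)oct-7-enoate | C=C(C(=O)OC)[C@@H]([C@@H](O)/C=C(/C)I)[C@H](OC(=O)[C@@H](C)CC)C[C@@](C)(O)/C=C/[Sn](CCCC)(CCCC)CCCC | intermediate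
24 | (1R,3R,4E)-3-hydroxy-1-{(2R,3R)-2-[(1Z)-2-iodoprop-1-en-1-yl]-4-methylidene-5-oxooxolan-3-yl}-3-methyl-5-(tributylstannyl)pent-4-en-1-yl (2S)-2-methylbutanoate | C=C1C(=O)O[C@@H](/C=C(/C)I)[C@H]1[C@H](OC(=O)[C@@H](C)CC)C[C@@](C)(O)/C=C/[Sn](CCCC)(CCCC)CCCC | intermediate
25 | (3aR,4R,6R,7E,10Z,11aS)-6-hydroxy-6,10-dimethyl-3-methylidene-2,9-dioxo-2,3,3a,4,5,6,9,11a-octahydrocyclodeca[b]furan-4-yl (2S)-2-methylbutanoate (CNP0315499.4) | C=C1C(=O)O[C@H]2/C=C(/C)C(=O)/C=C/[C@](C)(O)C[C@@H](OC(=O)[C@@H](C)CC)[C@@H]12 | target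

**Step count and risks**

Total steps: 14. Longest linear sequence: 10 steps (steps 1–6, then 11–14, from 1). The second branch (steps 7–10, from 14) has four steps before the union in step 11.

Three steps most likely to fail:

1. Step 14. The acyl–palladium intermediate may be captured by the neighbouring α-methylene lactone, or may oligomerise, before the strained ten-membered transmetalation. Fallback, which closes the ring by allylation instead: setting out from 12 and 18, an intermolecular carbonylative Stille coupling (Pd2(dba)3, AsPh3, CO, THF, 45 °C) gives methyl (4S,5Z,8E,10R)-3,10-dihydroxy-6,10-dimethyl-2-methylidene-7,12-dioxo-4-(triethylsilyloxy)dodeca-5,8-dienoate F1. NBS/Me2S then converts its allylic alcohol into methyl (2Z,4S,5Z,8E,10R)-2-(bromomethyl)-10-hydroxy-6,10-dimethyl-7,12-dioxo-4-(triethylsilyloxy)dodeca-2,5,8-trienoate F2. Indium powder in THF/H2O at 2 mM (or CrCl2 in DMF) closes the ten-membered ring by intramolecular 2-(methoxycarbonyl)allylation of the aldehyde (C7–C8 bond), giving methyl 2-[(1R,2R,4R,5E,8Z,10S)-2,4-dihydroxy-4,8-dimethyl-7-oxo-10-(triethylsilyloxy)cyclodeca-5,8-dien-1-yl]prop-2-enoate F3. Acylation with 21 gives methyl 2-[(1R,2R,4R,5E,8Z,10S)-4-hydroxy-4,8-dimethyl-2-{[(2S)-2-methylbutanoyl]oxy}-7-oxo-10-(triethylsilyloxy)cyclodeca-5,8-dien-1-yl]prop-2-enoate F4. PPTS/MeOH removes the TES group to give methyl 2-[(1S,2R,4R,5E,8Z,10S)-4,10-dihydroxy-4,8-dimethyl-2-{[(2S)-2-methylbutanoyl]oxy}-7-oxocyclodeca-5,8-dien-1-yl]prop-2-enoate F5 (not isolated), which lactonises and comes back to the route at 25.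

2. Step 11. The C6→C7 facial sense rests on a model rather than a direct precedent, the syn/anti ratio depends on the allylindium geometry, and the γ-silyloxy group can be lost by 1,4-elimination.

3. Step 5. The amine-catalysed reaction is slow, and the α-silyloxy β,γ-unsaturated aldehyde 10 can epimerise or move into conjugation meanwhile. Fallback, a stoichiometric aldol/elimination sequence at low temperature: setting out from 10, addition of the lithium enolate of methyl 3-(dimethylamino)propanoate (LDA, THF, −78 °C) gives methyl (4S,5Z)-2-[(dimethylamino)methyl]-3-hydroxy-6-iodo-4-(triethylsilyloxy)hept-5-enoate F6. N-Methylation with MeI gives [(4S,5Z)-3-hydroxy-6-iodo-2-(methoxycarbonyl)-4-(triethylsilyloxy)hept-5-en-1-yl]trimethylammonium iodide F7 (not isolated), and DBU eliminates trimethylamine to come back to the route at 12.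

**Further compounds**
F1 | step 14 | methyl (4S,5Z,8E,10R)-3,10-dihydroxy-6,10-dimethyl-2-methylidene-7,12-dioxo-4-(triethylsilyloxy)dodeca-5,8-dienoate | COC(=O)C(=C)C(O)[C@@H](O[Si](CC)(CC)CC)/C=C(/C)C(=O)/C=C/[C@](C)(O)CC=O
F2 | step 14 | methyl (2Z,4S,5Z,8E,10R)-2-(bromomethyl)-10-hydroxy-6,10-dimethyl-7,12-dioxo-4-(triethylsilyloxy)dodeca-2,5,8-trienoate | COC(=O)/C(CBr)=C/[C@@H](O[Si](CC)(CC)CC)/C=C(/C)C(=O)/C=C/[C@](C)(O)CC=O
F3 | step 14 | methyl 2-[(1R,2R,4R,5E,8Z,10S)-2,4-dihydroxy-4,8-dimethyl-7-oxo-10-(triethylsilyloxy)cyclodeca-5,8-dien-1-yl]prop-2-enoate | C=C(C(=O)OC)[C@H]1[C@@H](O[Si](CC)(CC)CC)/C=C(/C)C(=O)/C=C/[C@](C)(O)C[C@H]1O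
F4 | step 14 | methyl 2-[(1R,2R,4R,5E,8Z,10S)-4-hydroxy-4,8-dimethyl-2-{[(2S)-2-methylbutanoyl]oxy}-7-oxo-10-(triethylsilyloxy)cyclodeca-5,8-dien-1-yl]prop-2-enoate | C=C(C(=O)OC)[C@H]1[C@@H](O[Si](CC)(CC)CC)/C=C(/C)C(=O)/C=C/[C@](C)(O)C[C@H]1OC(=O)[C@@H](C)CC
F5 | step 14 | methyl 2-[(1S,2R,4R,5E,8Z,10S)-4,10-dihydroxy-4,8-dimethyl-2-{[(2S)-2-methylbutanoyl]oxy}-7-oxocyclodeca-5,8-dien-1-yl]prop-2-enoate | C=C(C(=O)OC)[C@H]1[C@@H](O)/C=C(/C)C(=O)/C=C/[C@](C)(O)C[C@H]1OC(=O)[C@@H](C)CC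
F6 | step 5 | methyl (4S,5Z)-2-[(dimethylamino)methyl]-3-hydroxy-6-iodo-4-(triethylsilyloxy)hept-5-enoate | COC(=O)C(CN(C)C)C(O)[C@@H](O[Si](CC)(CC)CC)/C=C(/C)I
F7 | step 5 | [(4S,5Z)-3-hydroxy-6-iodo-2-(methoxycarbonyl)-4-(triethylsilyloxy)hept-5-en-1-yl]trimethylammonium iodide | COC(=O)C(C[N+](C)(C)C)C(O)[C@@H](O[Si](CC)(CC)CC)/C=C(/C)I.[I-]
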